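## Retrosynthetic overview

1. The strategy rests on C7 of the carbocycle (ring atoms C4a, C5, C6, C7, C8, C8a; isochromene numbering). C7 is fully substituted, carries CH3 and the 2,6-disubstituted aroyloxy group, and lies between the C8 ketone and the trans C6 carbinol. The C8(=O)–C7(O-acyl) pair can therefore be read as the outcome of an enol ester epoxide rearrangement.
2. The C7–O ester bond is disconnected to a C7/C8 oxirane with the aroate on C8. This oxirane goes back to the O-aroylated enol of 2-methylcyclohexane-1,3-dione; C6 is set by a CBS reduction and relayed to C7 by directed epoxidation followed by inversion.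
3. The pyran is dismantled at O2–C3 (6-endo-dig hydroalkoxylation), at C1–C8a (formylation) and at C4–C4a (conjugate alkynylation of the C8a=C4a enone with a pentenynylzinc reagent made from crotonaldehyde).
4. Ring order: the arene and the carbocycle are bought, the oxirane is a temporary ring opened in the key step, and the pyran is the only ring built. It closes in the penultimate step, before global desilylation.

Key step: step 9

Remark on the chemistry: the target SMILES is read as (6R,7S), with the C6 hydroxyl and the C7 ester oxygen on opposite faces of the carbocycle. Isochromene locants (C1, O2, C3, C4, C4a, C5–C8, C8a) are used in the comments for all intermediates. "Aroate" means 2-methoxy-6-methyl-4-(triisopropylsilyloxy)benzoate, and TBSO means tert-butyldimethylsilyloxy.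

## Route

Step 1
Reactants: 1 2,4-dihydroxy-6-methylbenzaldehyde
Product: 2 2-hydroxy-6-methyl-4-(triisopropylsilyloxy)benzaldehyde
Conditions: TIPSCl (1.05 equiv), imidazole, CH2Cl2, 0 °C to rt
Reagents that add atoms: triisopropylsilyl chloride, CC(C)[Si](Cl)(C(C)C)C(C)C
Why: Chemoselective O-silylation; the 2-hydroxyl is hydrogen-bonded to the formyl oxygen and sterically flanked, so the bulky chlorosilane should react only at the free 4-hydroxyl.

Step 2
Reactants: 2 2-hydroxy-6-methyl-4-(triisopropylsilyloxy)benzaldehyde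
Product: 3 2-methoxy-6-methyl-4-(triisopropylsilyloxy)benzaldehyde
Conditions: MeI, K2CO3, dry acetone, 40 °C
Reagents that add atoms: iodomethane, CI
Why: Williamson etherification of the remaining chelated phenol under anhydrous carbonate conditions, which the hindered aryl triisopropylsilyl ether should tolerate.

Step 3
Reactants: 3 2-methoxy-6-methyl-4-(triisopropylsilyloxy)benzaldehyde
Product: 4 2-methoxy-6-methyl-4-(triisopropylsilyloxy)benzoic acid
Conditions: NaClO2, NaH2PO4, 2-methyl-2-butene, t-BuOH/THF/H2O, 0 °C to rt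
Reagents that add atoms: sodium chlorite, [Na+].[O-]Cl=O
Why: Pinnick oxidation takes the hindered aldehyde to the acid at buffered pH, and the alkene scavenger removes the hypochlorite by-product before it can chlorinate the electron-rich ring.

Step 4
Reactants: 4 2-methoxy-6-methyl-4-(triisopropylsilyloxy)benzoic acid
Product: 5 2-methoxy-6-methyl-4-(triisopropylsilyloxy)benzoyl chloride
Conditions: (COCl)2 (1.3 equiv), cat. Me2NCHO, CH2Cl2, 0 °C to rt; evaporate, use crude
Reagents that add atoms: oxalyl chloride, O=C(Cl)C(=O)Cl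
Why: Standard formamide-catalysed acid chloride formation; only gases are released, so the donor-rich 2,6-disubstituted acid chloride needs no purification.

Step 5
Reactants: 5 2-methoxy-6-methyl-4-(triisopropylsilyloxy)benzoyl chloride; 6 2-methylcyclohexane-1,3-dione
Product: 7 2-methyl-3-oxocyclohex-1-en-1-yl aroate (achiral enol aroate)
Conditions: Et3N (1.5 equiv), CH2Cl2, 0 °C to rt
Reagents that add atoms: none
Why: O-acylation of the ambident dione enolate by a hard acyl chloride; the C7 methyl group disfavours C-acylation, and nucleophilic catalysts that promote O-to-C acyl shifts are left out.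

Step 6
Reactants: 7 2-methyl-3-oxocyclohex-1-en-1-yl aroate
Product: 8 (3R)-3-hydroxy-2-methylcyclohex-1-en-1-yl aroate
Conditions: (S)-1-methyl-3,3-diphenyltetrahydro-1H,3H-pyrrolo[1,2-c][1,3,2]oxazaborole (15 mol %), BH3·SMe2 (0.8 equiv), THF, −30 °C; MeOH quench, neutral work-up
Reagents that add atoms: none
Why: Corey–Bakshi–Shibata 1,2-reduction; the ketone should bind the borane-loaded (S)-catalyst with the fully substituted C7=C8 alkenyl arm as the large group and the C5 methylene as the small one, so hydride is delivered in the sense that turns acetophenone into the (R)-alcohol and C6 is set as R.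

Step 7
Reactants: 8 (3R)-3-hydroxy-2-methylcyclohex-1-en-1-yl aroate
Product: 9 (1R,5R,6R)-5-hydroxy-6-methyl-7-oxabicyclo[4.1.0]heptan-1-yl aroate (oxirane oxygen syn to the hydroxyl)
Conditions: VO(acac)2 (3 mol %), t-BuOOH (anhydrous, decane, 1.5 equiv), CH2Cl2, 0 °C; filtration through Et3N-deactivated silica
Reagents that add atoms: tert-butyl hydroperoxide, CC(C)(C)OO
Why: Hydroxyl-directed epoxidation; the vanadium alkoxide of the C6 hydroxyl, held pseudoaxial by A(1,2) strain with the C7 methyl group, delivers the peroxide oxygen to its own face and so sets C7 and C8.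

Step 8
Reactants: 9 (1R,5R,6R)-5-hydroxy-6-methyl-7-oxabicyclo[4.1.0]heptan-1-yl aroate
Product: 10 (1R,5R,6R)-5-TBSO-6-methyl-7-oxabicyclo[4.1.0]heptan-1-yl aroate
Conditions: TBSCl (1.5 equiv), imidazole (3 equiv), Me2NCHO, 0 °C to rt
Reagents that add atoms: tert-butyldimethylsilyl chloride, CC(C)(C)[Si](C)(C)Cl
Why: Standard silylation under weakly basic conditions that should trigger neither Payne migration nor opening of the acyloxy oxirane; it removes the free hydroxyl as a competing nucleophile before the rearrangement.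

Step 9
Reactants: 10 (1R,5R,6R)-5-TBSO-6-methyl-7-oxabicyclo[4.1.0]heptan-1-yl aroate
Product: 11 (1S,2R)-2-TBSO-1-methyl-6-oxocyclohexyl aroate (ester oxygen and silyloxy group trans)
Conditions: YbCl3 (anhydrous, 10 mol %), 2,6-di-tert-butyl-4-methylpyridine (20 mol %), CH2Cl2, rt
Reagents that add atoms: none
Why: This is the rearrangement of an enol ester epoxide to an alpha-acyloxy ketone, a known reaction type that is stereospecific with inversion under thermal or weak Lewis acid conditions: ytterbium binds the oxirane oxygen and loosens C7–O, the aroyl C=O oxygen (held on the opposite ring face because the ester hangs from C8 anti to the oxirane) attacks C7 from the rear through a five-membered cyclic transition state, and the oxirane oxygen stays on C8 and becomes the ketone as the original C8–O(acyl) bond breaks. No ring of the target is closed; only the temporary oxirane is opened. The new C7 stereocentre is controlled by the epoxide configuration fixed in step 7 and is inverted, so the ester oxygen ends anti to the C6 silyloxy group (7S) while C6 is untouched. The step needs the invertive channel to win over the retentive one (C8–O opening with hand-over of the acyl group to the oxirane oxygen) and over proton loss from a free C7 cation. Tertiary C7, the ortho/para oxygen donors that make the carbonyl oxygen nucleophilic, the 2,6-disubstitution that blocks addition at the acyl carbon, and the hindered pyridine that removes traces of protic acid all favour inversion.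

Step 10
Reactants: 11 (1S,2R)-2-TBSO-1-methyl-6-oxocyclohexyl aroate
Product: 12 (1S,6R)-6-TBSO-1-methyl-2-(trimethylsilyloxy)cyclohex-2-en-1-yl aroate
Conditions: TMSOTf (1.3 equiv), Et3N (2 equiv), CH2Cl2, 0 °C
Reagents that add atoms: trimethylsilyl triflate, C[Si](C)(C)OS(=O)(=O)C(F)(F)F
Why: Soft enolisation; C7 is quaternary, so only C8a can lose a proton, and the amine base leaves the benzylic methyl group of the ortho-toluate and the ester untouched.

Step 11
Reactants: 12 (1S,6R)-6-TBSO-1-methyl-2-(trimethylsilyloxy)cyclohex-2-en-1-yl aroate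
Product: 13 (1S,6R)-6-TBSO-1-methyl-2-oxocyclohex-3-en-1-yl aroate
Conditions: Pd(OAc)2 (1.05 equiv), MeCN, rt
Reagents that add atoms: none
Why: Saegusa–Ito oxidation; exchange of silicon for divalent palladium at C8a and beta-hydride elimination from C4a install the C8a=C4a double bond under near-neutral conditions that should not provoke vinylogous loss of the C6 silyloxy group.

Step 12
Reactants: 14 (E)-but-2-enal (crotonaldehyde)
Product: 15 (3E)-1,1-dibromopenta-1,3-diene
Conditions: CBr4, PPh3, CH2Cl2, 0 °C; pentane trituration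
Reagents that add atoms: carbon tetrabromide, BrC(Br)(Br)Br
Why: Corey–Fuchs dibromoolefination (a Wittig-type reaction of the dibromomethylene ylide), which does not touch the E alkene.

Step 13
Reactants: 15 (3E)-1,1-dibromopenta-1,3-diene; 13 (1S,6R)-6-TBSO-1-methyl-2-oxocyclohex-3-en-1-yl aroate
Product: 18 (1S,4R,6R)-2,6-bis(TBSO)-1-methyl-4-[(E)-pent-3-en-1-yn-1-yl]cyclohex-2-en-1-yl aroate, via lithium pentenynide 16 (not isolated), via pentenynylzinc bromide 17 (not isolated)
Conditions: 15, n-BuLi (2.05 equiv), Et2O, −78 to 0 °C; ZnBr2 (THF), 0 °C; then 13, TBSOTf (1.5 equiv), Et2O/THF, −40 °C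
Reagents that add atoms: tert-butyldimethylsilyl triflate, CC(C)(C)[Si](C)(C)OS(=O)(=O)C(F)(F)F; for the intermediates only: n-BuLi, [Li]CCCC (Li of 16); ZnBr2, Br[Zn]Br (Zn and Br of 17)
Why: The second half of the Corey–Fuchs sequence gives the acetylide, and silyl triflate-promoted 1,4-addition of alkynylzinc halides is an established way to alkynylate s-trans cyclic enones; axial attack anti to the C6 substituent should give the 4a,6-trans adduct (4aR), a centre that is deleted in step 17.

Step 14
Reactants: 18 (1S,4R,6R)-2,6-bis(TBSO)-1-methyl-4-[(E)-pent-3-en-1-yn-1-yl]cyclohex-2-en-1-yl aroate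
Product: 19 (1S,2R,4R)-2-TBSO-1-methyl-6-oxo-4-[(E)-pent-3-en-1-yn-1-yl]cyclohexyl aroate
Conditions: 1 M aq. HCl, THF, 0 °C
Reagents that add atoms: none
Why: Acid hydrolysis of the silyl enol ether, which is far more labile than the hindered secondary alkyl TBS ether or the acid-stable aryl TIPS ether; C8a becomes CH2, so no stereocentre arises.

Step 15
Reactants: 19 (1S,2R,4R)-2-TBSO-1-methyl-6-oxo-4-[(E)-pent-3-en-1-yn-1-yl]cyclohexyl aroate
Product: 21 (1S,2R,4S,5Z)-2-TBSO-5-(hydroxymethylidene)-1-methyl-6-oxo-4-[(E)-pent-3-en-1-yn-1-yl]cyclohexyl aroate, via lithium enolate 20 (not isolated)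
Conditions: LiN(SiMe3)2 (1.15 equiv), THF, −78 °C; HCO2CH2CF3 (2 equiv), −78 °C; cold 0.5 M HCl
Reagents that add atoms: 2,2,2-trifluoroethyl formate, O=COCC(F)(F)F; for intermediate 20 only: LiN(SiMe3)2, [Li]N([Si](C)(C)C)[Si](C)(C)C
Why: Kinetic Claisen-type formylation at C8a, the only enolisable position, brings in C1; the silazide is too weak to deprotonate the ortho-toluate methyl group, and the activated formate reacts at −78 °C and releases only poorly nucleophilic trifluoroethoxide, which spares the aryl silyl ether and the ester better than the ethyl formate/alkoxide variant would.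

Step 16
Reactants: 21 (1S,2R,4S,5Z)-2-TBSO-5-(hydroxymethylidene)-1-methyl-6-oxo-4-[(E)-pent-3-en-1-yn-1-yl]cyclohexyl aroate
Product: 22 (1S,2R,4S,5R)-2-TBSO-5-formyl-1-methyl-6-oxo-4-[(E)-pent-3-en-1-yn-1-yl]-5-(phenylselanyl)cyclohexyl aroate
Conditions: PhSeCl (1.05 equiv), pyridine (1.2 equiv), CH2Cl2, 0 °C
Reagents that add atoms: benzeneselenenyl chloride, Cl[Se]c1ccccc1
Why: Alpha-selenenylation of a beta-dicarbonyl enol with the moderated PhSeCl–pyridine complex, the enol being far more nucleophilic than the enyne; A(1,3) strain with the exocyclic hydroxymethylidene group holds the C4a alkynyl group axial, so selenium should enter C8a from the opposite face, cis to C4a–H (8aR).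

Step 17
Reactants: 22 (1S,2R,4S,5R)-2-TBSO-5-formyl-1-methyl-6-oxo-4-[(E)-pent-3-en-1-yn-1-yl]-5-(phenylselanyl)cyclohexyl aroate
Product: 24 (1S,6R)-6-TBSO-3-formyl-1-methyl-2-oxo-4-[(E)-pent-3-en-1-yn-1-yl]cyclohex-3-en-1-yl aroate, via selenoxide 23 (not isolated)
Conditions: 30% aq. H2O2 (2.5 equiv), CH2Cl2, 0 °C
Reagents that add atoms: for intermediate 23 only: hydrogen peroxide, OO (no atom of it stays in 24)
Why: Selenoxide syn elimination; C4a–H is the only beta-hydrogen and lies syn to selenium, so the cyclic elimination restores the C4a=C8a double bond at or below room temperature and erases both temporary stereocentres.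

Step 18
Reactants: 24 (1S,6R)-6-TBSO-3-formyl-1-methyl-2-oxo-4-[(E)-pent-3-en-1-yn-1-yl]cyclohex-3-en-1-yl aroate
Product: 25 (1S,6R)-6-TBSO-3-(hydroxymethyl)-1-methyl-2-oxo-4-[(E)-pent-3-en-1-yn-1-yl]cyclohex-3-en-1-yl aroate
Conditions: i-Bu2AlH (1.05 equiv), CH2Cl2, −78 °C; aq. KNaC4H4O6 (potassium sodium tartrate)
Reagents that add atoms: none
Why: Chemoselective 1,2-reduction; at −78 °C one equivalent of this 1,2-selective aluminium hydride should attack the open formyl group much faster than the C8 ketone (flanked by quaternary C7 and a tetrasubstituted alkene carbon) or the 2,6-disubstituted aroate, and it avoids the conjugate reduction that borohydrides tend to give with doubly activated alkenes.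

Step 19
Reactants: 25 (1S,6R)-6-TBSO-3-(hydroxymethyl)-1-methyl-2-oxo-4-[(E)-pent-3-en-1-yn-1-yl]cyclohex-3-en-1-yl aroate
Product: 26 (6R,7S)-6-TBSO-7-methyl-8-oxo-3-[(E)-prop-1-en-1-yl]-5,6,7,8-tetrahydro-1H-isochromen-7-yl aroate
Conditions: Ph3PAuNTf2 (5 mol %), CH2Cl2, 0 °C to rt
Reagents that add atoms: none
Why: Alkyne hydroalkoxylation (cycloisomerisation) under monovalent gold catalysis; the C1 hydroxyl adds anti to the activated alkyne at C3 (6-endo-dig) and protodeauration places H on C4, C3 being preferred over C4 (5-exo-dig) because it is the delta terminus of the C8 enone and is stabilised by the propenyl group.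

Step 20
Reactants: 26 (6R,7S)-6-TBSO-7-methyl-8-oxo-3-[(E)-prop-1-en-1-yl]-5,6,7,8-tetrahydro-1H-isochromen-7-yl aroate
Product: 27 (6R,7S)-6-hydroxy-7-methyl-8-oxo-3-[(E)-prop-1-en-1-yl]-5,6,7,8-tetrahydro-1H-isochromen-7-yl 4-hydroxy-2-methoxy-6-methylbenzoate (target CNP0187389.3)
Conditions: HF·pyridine, excess pyridine, THF, 0 °C to rt
Reagents that add atoms: none
Why: Global fluoride-mediated desilylation of the aryl TIPS and secondary TBS ethers in a buffered, non-basic medium, which should avoid retro-aldol cleavage at C6–C7, vinylogous elimination of the C6 oxygen and migration of the hindered aroyl group.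

## Compound list

1 | 2,4-dihydroxy-6-methylbenzaldehyde | Cc1cc(O)cc(O)c1C=O | starting material
2 | 2-hydroxy-6-methyl-4-(triisopropylsilyloxy)benzaldehyde | Cc1cc(O[Si](C(C)C)(C(C)C)C(C)C)cc(O)c1C=O | intermediate
3 | 2-methoxy-6-methyl-4-(triisopropylsilyloxy)benzaldehyde | COc1cc(O[Si](C(C)C)(C(C)C)C(C)C)cc(C)c1C=O | intermediate
4 | 2-methoxy-6-methyl-4-(triisopropylsilyloxy)benzoic acid | COc1cc(O[Si](C(C)C)(C(C)C)C(C)C)cc(C)c1C(=O)O | intermediate
5 | 2-methoxy-6-methyl-4-(triisopropylsilyloxy)benzoyl chloride | COc1cc(O[Si](C(C)C)(C(C)C)C(C)C)cc(C)c1C(=O)Cl | intermediate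
6 | 2-methylcyclohexane-1,3-dione | CC1C(=O)CCCC1=O | starting material
7 | 2-methyl-3-oxocyclohex-1-en-1-yl 2-methoxy-6-methyl-4-(triisopropylsilyloxy)benzoate | COc1cc(O[Si](C(C)C)(C(C)C)C(C)C)cc(C)c1C(=O)OC1=C(C)C(=O)CCC1 | intermediate
8 | (3R)-3-hydroxy-2-methylcyclohex-1-en-1-yl 2-methoxy-6-methyl-4-(triisopropylsilyloxy)benzoate | COc1cc(O[Si](C(C)C)(C(C)C)C(C)C)cc(C)c1C(=O)OC1=C(C)[C@H](O)CCC1 | intermediate
9 | (1R,5R,6R)-5-hydroxy-6-methyl-7-oxabicyclo[4.1.0]heptan-1-yl 2-methoxy-6-methyl-4-(triisopropylsilyloxy)benzoate | COc1cc(O[Si](C(C)C)(C(C)C)C(C)C)cc(C)c1C(=O)O[C@@]12O[C@]1(C)[C@H](O)CCC2 | intermediate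
10 | (1R,5R,6R)-5-(tert-butyldimethylsilyloxy)-6-methyl-7-oxabicyclo[4.1.0]heptan-1-yl 2-methoxy-6-methyl-4-(triisopropylsilyloxy)benzoate | COc1cc(O[Si](C(C)C)(C(C)C)C(C)C)cc(C)c1C(=O)O[C@@]12O[C@]1(C)[C@H](O[Si](C)(C)C(C)(C)C)CCC2 | intermediate
11 | (1S,2R)-2-(tert-butyldimethylsilyloxy)-1-methyl-6-oxocyclohexyl 2-methoxy-6-methyl-4-(triisopropylsilyloxy)benzoate | O=C1[C@@](C)(OC(=O)c2c(C)cc(O[Si](C(C)C)(C(C)C)C(C)C)cc2OC)[C@H](O[Si](C)(C)C(C)(C)C)CCC1 | intermediate
12 | (1S,6R)-6-(tert-butyldimethylsilyloxy)-1-methyl-2-(trimethylsilyloxy)cyclohex-2-en-1-yl 2-methoxy-6-methyl-4-(triisopropylsilyloxy)benzoate | C[Si](C)(C)OC1=CCC[C@@H](O[Si](C)(C)C(C)(C)C)[C@]1(C)OC(=O)c1c(C)cc(O[Si](C(C)C)(C(C)C)C(C)C)cc1OC | intermediate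
13 | (1S,6R)-6-(tert-butyldimethylsilyloxy)-1-methyl-2-oxocyclohex-3-en-1-yl 2-methoxy-6-methyl-4-(triisopropylsilyloxy)benzoate | O=C1[C@@](C)(OC(=O)c2c(C)cc(O[Si](C(C)C)(C(C)C)C(C)C)cc2OC)[C@H](O[Si](C)(C)C(C)(C)C)CC=C1 | intermediate
14 | (E)-but-2-enal | C/C=C/C=O | starting material
15 | (3E)-1,1-dibromopenta-1,3-diene | C/C=C/C=C(Br)Br | intermediate
16 | lithium (E)-pent-3-en-1-yn-1-ide (not isolated) | [Li]C#C/C=C/C | intermediate
17 | bromo[(E)-pent-3-en-1-yn-1-yl]zinc (not isolated) | Br[Zn]C#C/C=C/C | intermediate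
18 | (1S,4R,6R)-2,6-bis(tert-butyldimethylsilyloxy)-1-methyl-4-[(E)-pent-3-en-1-yn-1-yl]cyclohex-2-en-1-yl 2-methoxy-6-methyl-4-(triisopropylsilyloxy)benzoate | CC(C)(C)[Si](C)(C)OC1=C[C@H](C#C/C=C/C)C[C@@H](O[Si](C)(C)C(C)(C)C)[C@]1(C)OC(=O)c1c(C)cc(O[Si](C(C)C)(C(C)C)C(C)C)cc1OC | intermediate
19 | (1S,2R,4R)-2-(tert-butyldimethylsilyloxy)-1-methyl-6-oxo-4-[(E)-pent-3-en-1-yn-1-yl]cyclohexyl 2-methoxy-6-methyl-4-(triisopropylsilyloxy)benzoate | O=C1[C@@](C)(OC(=O)c2c(C)cc(O[Si](C(C)C)(C(C)C)C(C)C)cc2OC)[C@H](O[Si](C)(C)C(C)(C)C)C[C@@H](C#C/C=C/C)C1 | intermediate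
20 | lithium C8/C8a enolate of 19 (not isolated) | [Li]OC1=C[C@H](C#C/C=C/C)C[C@@H](O[Si](C)(C)C(C)(C)C)[C@]1(C)OC(=O)c1c(C)cc(O[Si](C(C)C)(C(C)C)C(C)C)cc1OC | intermediate
21 | (1S,2R,4S,5Z)-2-(tert-butyldimethylsilyloxy)-5-(hydroxymethylidene)-1-methyl-6-oxo-4-[(E)-pent-3-en-1-yn-1-yl]cyclohexyl 2-methoxy-6-methyl-4-(triisopropylsilyloxy)benzoate | O/C=C1\C(=O)[C@@](C)(OC(=O)c2c(C)cc(O[Si](C(C)C)(C(C)C)C(C)C)cc2OC)[C@H](O[Si](C)(C)C(C)(C)C)C[C@H]1C#C/C=C/C | intermediate
22 | (1S,2R,4S,5R)-2-(tert-butyldimethylsilyloxy)-5-formyl-1-methyl-6-oxo-4-[(E)-pent-3-en-1-yn-1-yl]-5-(phenylselanyl)cyclohexyl 2-methoxy-6-methyl-4-(triisopropylsilyloxy)benzoate | O=C1[C@@](C)(OC(=O)c2c(C)cc(O[Si](C(C)C)(C(C)C)C(C)C)cc2OC)[C@H](O[Si](C)(C)C(C)(C)C)C[C@@H](C#C/C=C/C)[C@]1(C=O)[Se]c1ccccc1 | intermediate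
23 | selenoxide of 22, configuration at selenium undefined (not isolated) | O=C1[C@@](C)(OC(=O)c2c(C)cc(O[Si](C(C)C)(C(C)C)C(C)C)cc2OC)[C@H](O[Si](C)(C)C(C)(C)C)C[C@@H](C#C/C=C/C)[C@]1(C=O)[Se](=O)c1ccccc1 | intermediate
24 | (1S,6R)-6-(tert-butyldimethylsilyloxy)-3-formyl-1-methyl-2-oxo-4-[(E)-pent-3-en-1-yn-1-yl]cyclohex-3-en-1-yl 2-methoxy-6-methyl-4-(triisopropylsilyloxy)benzoate | O=C1[C@@](C)(OC(=O)c2c(C)cc(O[Si](C(C)C)(C(C)C)C(C)C)cc2OC)[C@H](O[Si](C)(C)C(C)(C)C)CC(C#C/C=C/C)=C1C=O | intermediate
25 | (1S,6R)-6-(tert-butyldimethylsilyloxy)-3-(hydroxymethyl)-1-methyl-2-oxo-4-[(E)-pent-3-en-1-yn-1-yl]cyclohex-3-en-1-yl 2-methoxy-6-methyl-4-(triisopropylsilyloxy)benzoate | O=C1[C@@](C)(OC(=O)c2c(C)cc(O[Si](C(C)C)(C(C)C)C(C)C)cc2OC)[C@H](O[Si](C)(C)C(C)(C)C)CC(C#C/C=C/C)=C1CO | intermediate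
26 | (6R,7S)-6-(tert-butyldimethylsilyloxy)-7-methyl-8-oxo-3-[(E)-prop-1-en-1-yl]-5,6,7,8-tetrahydro-1H-isochromen-7-yl 2-methoxy-6-methyl-4-(triisopropylsilyloxy)benzoate | C/C=C/C1=CC2=C(CO1)C(=O)[C@@](C)(OC(=O)c1c(C)cc(O[Si](C(C)C)(C(C)C)C(C)C)cc1OC)[C@H](O[Si](C)(C)C(C)(C)C)C2 | intermediate
27 | (6R,7S)-6-hydroxy-7-methyl-8-oxo-3-[(E)-prop-1-en-1-yl]-5,6,7,8-tetrahydro-1H-isochromen-7-yl 4-hydroxy-2-methoxy-6-methylbenzoate | C/C=C/C1=CC2=C(CO1)C(=O)[C@@](C)(OC(=O)c1c(C)cc(O)cc1OC)[C@H](O)C2 | target

## Step count and risks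

Total step count: 20.
Longest linear sequence: 19 steps, from 1 to 27 through steps 1–11 and 13–20. Step 12 lies on the side branch.

**Step 9 (rearrangement of the enol aroate epoxide).**
- The electron-withdrawing C6 silyloxy group may slow the loosening of C7–O.
- More forcing conditions may let that bond ionise fully, with loss of stereospecificity or proton loss next to C7.
- The fallback uses the complementary stereochemical pairing, an epoxide on the other face combined with retention. It sets out from 8 and comes back at 11.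
- Compound 8 is silylated first (TBSCl, imidazole, Me2NCHO) to give the allylic silyl ether F1.
- With the hydroxyl masked and the bulky silyloxy group held pseudoaxial by A(1,2) strain, 3-chloroperbenzoic acid (CH2Cl2, 0 °C) should epoxidise the face anti to it and give the anti enol aroate epoxide F2.
- Catalytic anhydrous p-toluenesulfonic acid (CH2Cl2, 0 °C) then triggers the known retentive variant of the rearrangement. The C8–O oxirane bond opens toward the acyloxy-stabilised cation, the C7–O bond is never broken, and the donor-rich aroyl group, which can leave in an acylium-like manner, is handed over to that oxygen.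
- Because the oxygen already sits anti to the C6 silyloxy group, the product is 11.

**Step 17 (selenoxide elimination to the 2-formyl enynyl enone).**
- As it forms, the doubly activated C4a=C8a alkene may be attacked by peroxide or by the selenium by-products, and the aldehyde may be over-oxidised.
- The fallback reverses the order of reduction and elimination, so the formyl enone never exists. It sets out from 22 and comes back at 25, and so also replaces step 18.
- The unconjugated aldehyde of 22 is reduced with i-Bu2AlH (1.05 equiv, CH2Cl2, −78 °C). The C8 ketone now lies between two quaternary carbons, and the product is the hydroxymethyl selenide F3.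
- Oxidation with H2O2 (CH2Cl2, 0 °C) gives its selenoxide F4.
- F4 should eliminate away from the carbinol carbon, as beta-hydroxy selenoxides generally do, and toward C4a–H to give 25.

**Step 19 (6-endo-dig cycloisomerisation).**
- The hydroxyl may attack C4 instead (5-exo-dig), followed by aromatisation of the alkylidene dihydrofuran to a fused furan.
- The fallback closes the ring from the aldehyde oxidation level. It sets out from 24 and comes back at 26, and so also bypasses step 18.
- AgOTf (10 mol %) and CF3CO2H (1.1 equiv) in ClCH2CH2Cl let the formyl oxygen add to C3. Only the 6-endo mode leads to an aromatic pyrylium ring, the pyrylium trifluoroacetate F5.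
- F5 is reduced in the same flask at its unsubstituted C1 position by diethyl 2,6-dimethyl-1,4-dihydropyridine-3,5-dicarboxylate (Hantzsch ester). This is the known cyclisation/transfer-hydrogenation route from ortho-alkynyl carbonyl compounds to 1H-isochromenes.

## Further compounds

F1 | step 9 | (3R)-3-(tert-butyldimethylsilyloxy)-2-methylcyclohex-1-en-1-yl 2-methoxy-6-methyl-4-(triisopropylsilyloxy)benzoate | COc1cc(O[Si](C(C)C)(C(C)C)C(C)C)cc(C)c1C(=O)OC1=C(C)[C@H](O[Si](C)(C)C(C)(C)C)CCC1
F2 | step 9 | (1S,5R,6S)-5-(tert-butyldimethylsilyloxy)-6-methyl-7-oxabicyclo[4.1.0]heptan-1-yl 2-methoxy-6-methyl-4-(triisopropylsilyloxy)benzoate (oxirane oxygen anti to the silyloxy group) | COc1cc(O[Si](C(C)C)(C(C)C)C(C)C)cc(C)c1C(=O)O[C@]12O[C@@]1(C)[C@H](O[Si](C)(C)C(C)(C)C)CCC2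
F3 | step 17 | (1S,2R,4S,5R)-2-(tert-butyldimethylsilyloxy)-5-(hydroxymethyl)-1-methyl-6-oxo-4-[(E)-pent-3-en-1-yn-1-yl]-5-(phenylselanyl)cyclohexyl 2-methoxy-6-methyl-4-(triisopropylsilyloxy)benzoate | O=C1[C@@](C)(OC(=O)c2c(C)cc(O[Si](C(C)C)(C(C)C)C(C)C)cc2OC)[C@H](O[Si](C)(C)C(C)(C)C)C[C@@H](C#C/C=C/C)[C@]1(CO)[Se]c1ccccc1
F4 | step 17 | selenoxide of F3, configuration at selenium undefined | O=C1[C@@](C)(OC(=O)c2c(C)cc(O[Si](C(C)C)(C(C)C)C(C)C)cc2OC)[C@H](O[Si](C)(C)C(C)(C)C)C[C@@H](C#C/C=C/C)[C@]1(CO)[Se](=O)c1ccccc1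
F5 | step 19 | (6R,7S)-6-(tert-butyldimethylsilyloxy)-7-[2-methoxy-6-methyl-4-(triisopropylsilyloxy)benzoyloxy]-7-methyl-8-oxo-3-[(E)-prop-1-en-1-yl]-5,6,7,8-tetrahydroisochromenylium trifluoroacetate | C/C=C/c1cc2c(c[o+]1)C(=O)[C@@](C)(OC(=O)c1c(C)cc(O[Si](C(C)C)(C(C)C)C(C)C)cc1OC)[C@H](O[Si](C)(C)C(C)(C)C)C2.[O-]C(=O)C(F)(F)F
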